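## Retrosynthetic overview
- **Feature:** the carbocycle of the benzofuran (C3a-C4-C5-C6-C7-C7a) has oxygen on C4 and C6, meta to each other, and the quaternary carbon of the 1,1-dimethylallyl group on C7, next to C7a. A 2-furyl(tert-alkyl)ketene (C7 and C4, with furan C2/C3 as C7a/C3a) and a terminal ynol ether (C5, C6) leave exactly this pattern.
- **Key disconnection:** C4-C5 and C6-C7 are formed by a [2+2] to a 3-alkoxycyclobutenone, then C3a-C4 by 4-pi opening and 6-pi closure on furan C3. The precursors are a 2-furyl-3,3-dimethylpent-4-enoyl chloride and 2-(trimethylsilyl)ethyl ethynyl ether.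
- **Earlier bonds:** the bond from C7 to the quaternary carbon is made as an sp3-sp3 bond by Ireland-Claisen shift of a prenyl furylacetate. The furan C5-aryl bond is made by palladium C-H arylation of methyl 2-furylacetate.
- **Chroman:** the 5-bromochroman comes from 1-bromo-3,5-dimethoxybenzene by acylation next to bromine, ortho-demethylation with oxa-Michael closure, and deoxygenation. This sequence fixes the regiochemistry.
- **Ring order:** the pyran ring of the chroman is made first, the furan is bought, and the benzene ring of the benzofuran is made last. Thiolate (C7' methyl) and fluoride (C6 silylethyl) then free the triol.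

Key step: step 10

Remark: the target has no stereocentre. The stereocentres that arise on the way are carried racemic and vanish on ketene formation or aromatisation.

## Route

Step 1
Reactants: 1 1-bromo-3,5-dimethoxybenzene; 2 3-methylbut-2-enoyl chloride
Product: 3 1-(2-bromo-4,6-dimethoxyphenyl)-3-methylbut-2-en-1-one
Conditions: AlCl3 (1.2 equiv), CH2Cl2, 0 °C; ice-cold 1 M HCl
Reagents that add atoms: none
Why: Friedel-Crafts acylation goes para to one methoxy group (the carbon next to bromine), as formylation and halogenation of this arene do, which places bromine peri to the future C4 of the chroman, whereas acid-catalysed prenol annulation of 5-bromoresorcinol would suffer from competing attack between the two hydroxyl groups.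

Step 2
Reactants: 3 1-(2-bromo-4,6-dimethoxyphenyl)-3-methylbut-2-en-1-one
Product: 5 5-bromo-7-methoxy-2,2-dimethylchroman-4-one, via hydroxy enone 4 (not isolated)
Conditions: BCl3 (1.3 equiv), CH2Cl2, -78→0 °C; H2O; crude in MeOH, K2CO3 (0.2 equiv), 23 °C
Reagents that add atoms: none
Why: Chelation-controlled ether cleavage (BCl3 bound to the ketone removes only the ortho methyl group) is followed by 6-endo-trig oxa-Michael addition of the freed phenoxide to the beta,beta-dimethyl enone, which closes the pyranone ring.

Step 3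
Reactants: 5 5-bromo-7-methoxy-2,2-dimethylchroman-4-one
Product: 6 5-bromo-7-methoxy-2,2-dimethylchroman
Conditions: Et3SiH (3 equiv), CF3CO2H, 23→50 °C
Reagents that add atoms: none
Why: Ionic hydrogenation takes the ketone to CH2 because the benzylic cation is stabilised by the ortho and para oxygens and accepts hydride twice, while aryl bromide, methyl ether and the acid-stable chroman ring are inert.

Step 4
Reactants: 7 2-furylacetic acid
Product: 8 methyl 2-(furan-2-yl)acetate
Conditions: MeI (1.2 equiv), K2CO3 (1.2 equiv), DMF, 23 °C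
Reagents that add atoms: iodomethane, CI
Why: SN2 alkylation of the carboxylate makes the ester without the acid that a Fischer esterification would bring to the C5-unsubstituted furan.

Step 5
Reactants: 6 5-bromo-7-methoxy-2,2-dimethylchroman; 8 methyl 2-(furan-2-yl)acetate
Product: 9 methyl 2-[5-(7-methoxy-2,2-dimethylchroman-5-yl)furan-2-yl]acetate
Conditions: Pd(OAc)2 (5 mol %), PCy3·HBF4 (10 mol %), PivOH (30 mol %), K2CO3 (1.5 equiv), 8 (2 equiv), DMA, 110 °C
Reagents that add atoms: none
Why: Direct C-H arylation by concerted metalation-deprotonation takes place at the free alpha position C5 of a 2-substituted furan, the weak base leaves the ester alpha-CH2 alone, and a methyl ester is used here because zerovalent palladium would ionise a prenyl ester.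

Step 6
Reactants: 9 methyl 2-[5-(7-methoxy-2,2-dimethylchroman-5-yl)furan-2-yl]acetate; 10 prenol (3-methylbut-2-en-1-ol)
Product: 11 3-methylbut-2-enyl 2-[5-(7-methoxy-2,2-dimethylchroman-5-yl)furan-2-yl]acetate
Conditions: Ti(OiPr)4 (10 mol %), 10 (8 equiv), PhMe, 100 °C, 4 Å MS (removal of MeOH)
Reagents that add atoms: none
Why: Titanate-catalysed transesterification under neutral conditions, driven by removal of methanol, installs the allylic ester only after the palladium step and leaves the furan untouched.

Step 7
Reactants: 11 3-methylbut-2-enyl 2-[5-(7-methoxy-2,2-dimethylchroman-5-yl)furan-2-yl]acetate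
Product: 14 2-[5-(7-methoxy-2,2-dimethylchroman-5-yl)furan-2-yl]-3,3-dimethylpent-4-enoic acid (racemic), via silyl ketene acetal 12 (not isolated), via silyl ester 13 (not isolated)
Conditions: LiN(iPr)2 (1.2 equiv), THF, -78 °C; Me3SiCl (1.5 equiv); -78→60 °C; dilute HCl
Reagents that add atoms: none
Why: The Ireland-Claisen [3,3] shift joins the furyl-bearing carbon to the dimethyl-substituted terminus of the prenyl group, so the hindered bond to the quaternary carbon is made intramolecularly between two sp3 centres, and the new stereocentre is racemic and is erased in step 10.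

Step 8
Reactants: 14 2-[5-(7-methoxy-2,2-dimethylchroman-5-yl)furan-2-yl]-3,3-dimethylpent-4-enoic acid
Product: 15 2-[5-(7-methoxy-2,2-dimethylchroman-5-yl)furan-2-yl]-3,3-dimethylpent-4-enoyl chloride (racemic)
Conditions: (COCl)2 (1.5 equiv), DMF (cat.), CH2Cl2, 0→23 °C; evaporate
Reagents that add atoms: oxalyl chloride, O=C(Cl)C(=O)Cl
Why: Acid chloride formation through the chloroiminium salt of DMF gives only gaseous by-products, so crude 15 is used after evaporation, and the 2,5-disubstituted furan and the monosubstituted alkene tolerate brief contact with HCl at or below room temperature.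

Step 9
Reactants: 16 2-(trimethylsilyl)ethanol; 17 trichloroethylene
Product: 21 [2-(ethynyloxy)ethyl]trimethylsilane, via dichlorovinyl ether 18 (not isolated), via chloroalkynyl ether 19 (not isolated), via lithium acetylide 20 (not isolated)
Conditions: KH (1.1 equiv), THF, 0 °C; 17, -50→23 °C; n-BuLi (2.3 equiv), -78→-40 °C; H2O, -78 °C; distil under reduced pressure
Reagents that add atoms: none
Why: This is the trichloroethylene route to ynol ethers (alkoxide addition, elimination of LiCl, lithium-chlorine exchange, protonation), and the silylethyl group is chosen because the C6 ether will sit meta to a phenoxide, where thiolate SN2 cleavage of a plain ethyl ether stalls, while fluoride-induced loss of ethene does not depend on that.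

Step 10
Reactants: 15 2-[5-(7-methoxy-2,2-dimethylchroman-5-yl)furan-2-yl]-3,3-dimethylpent-4-enoyl chloride; 21 [2-(ethynyloxy)ethyl]trimethylsilane
Product: 26 7-(1,1-dimethylallyl)-2-(7-methoxy-2,2-dimethylchroman-5-yl)-6-[2-(trimethylsilyl)ethoxy]benzofuran-4-ol, via ketene 22 (not isolated), via cyclobutenone 23 (not isolated), via dienylketene 24 (not isolated), via dienone 25 (not isolated)
Conditions: Et3N (2 equiv), PhMe, 23→60 °C, filter under Ar; 21 (3 equiv), 1 M, 23→45 °C; strip excess 21; PhMe (0.05 M), 110 °C
Reagents that add atoms: none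
Why: Et3N removes the furyl-activated alpha hydrogen of 15 and chloride leaves, giving ketene 22, which is too hindered to dimerise, so the ammonium salt can be filtered off before the acid-sensitive alkyne is added. Bond C4-C5 forms first, between the nucleophilic CH terminus of 21 and the central ketene carbon approached in the ketene plane past the flat furan, and collapse of the enolate/alkoxyvinyl cation pair at the enolate carbon then makes C6-C7, so the polarity of the ynol ether alone sets the regiochemistry of this stepwise [2+2] closure of the four-membered ring to 23. On heating, the C1-C4 bond of 23 (the old C=C of the ketene) is cleaved in a reversible conrotatory 4-pi opening in which the bulky tert-alkyl group turns outward, and only isomer 24 with the furan turned inward is drained by disrotatory 6-pi electrocyclic closure of the ketene carbon onto furan C3 (C3a-C4), which closes the benzene ring before dienone 25 tautomerises to phenol 26. The reaction type is the Danheiser-type benzannulation through a ketene-alkoxyalkyne cyclobutenone, known with closure onto furans, and tert-butylcyanoketene shows that a tertiary alkyl group on a ketene does not in itself block the cycloaddition, although a furyl(tert-alkyl)ketene is an untested extreme of the class. The stereocentres of 15, 23 and 25 are racemic and vanish in the aromatic product, so none has to be controlled. Capture of the cationic carbon by furan C3 before four-ring closure would only swap ether and phenol between C4 and C6, a difference that steps 11 and 12 erase, and the vinyl group cannot reach the ketene of 22 across its one-carbon tether.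

Step 11
Reactants: 26 7-(1,1-dimethylallyl)-2-(7-methoxy-2,2-dimethylchroman-5-yl)-6-[2-(trimethylsilyl)ethoxy]benzofuran-4-ol
Product: 27 7-(1,1-dimethylallyl)-2-(7-hydroxy-2,2-dimethylchroman-5-yl)-6-[2-(trimethylsilyl)ethoxy]benzofuran-4-ol
Conditions: NaSEt (6 equiv), DMF, 120 °C, Ar; AcOH, 0 °C
Reagents that add atoms: none
Why: Thiolate SN2 demethylation cleaves the only methyl ether, which sits on the chroman ring that carries no phenoxide, the basic medium keeps the ortho-(1,1-dimethylallyl)phenol from acid-induced cyclisation and does not touch the vinyl group, and any early loss of the silylethyl group only anticipates step 12.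

Step 12
Reactants: 27 7-(1,1-dimethylallyl)-2-(7-hydroxy-2,2-dimethylchroman-5-yl)-6-[2-(trimethylsilyl)ethoxy]benzofuran-4-ol
Product: 28 7-(1,1-dimethylallyl)-2-(7-hydroxy-2,2-dimethylchroman-5-yl)benzofuran-4,6-diol (target)
Conditions: Bu4NF (1 M in THF, 6 equiv), DMF, 70 °C, Ar; AcOH, 0 °C
Reagents that add atoms: none
Why: Fluoride attacks silicon and triggers beta-elimination of ethene and Me3SiF, a cleavage that needs neither SN2 attack at carbon nor acid, so it should proceed on the phenoxide-bearing ring and leave the vinyl group and the chroman intact.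

## Compound list
1 | 1-bromo-3,5-dimethoxybenzene | COc1cc(Br)cc(OC)c1 | starting material
2 | 3-methylbut-2-enoyl chloride | CC(C)=CC(=O)Cl | starting material
3 | 1-(2-bromo-4,6-dimethoxyphenyl)-3-methylbut-2-en-1-one | CC(C)=CC(=O)c1c(Br)cc(OC)cc1OC | intermediate
4 | 1-(2-bromo-6-hydroxy-4-methoxyphenyl)-3-methylbut-2-en-1-one | CC(C)=CC(=O)c1c(Br)cc(OC)cc1O | intermediate
5 | 5-bromo-7-methoxy-2,2-dimethylchroman-4-one | COc1cc(Br)c2c(c1)OC(C)(C)CC2=O | intermediate
6 | 5-bromo-7-methoxy-2,2-dimethylchroman | COc1cc(Br)c2c(c1)OC(C)(C)CC2 | intermediate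
7 | 2-furylacetic acid | OC(=O)Cc1ccco1 | starting material
8 | methyl 2-(furan-2-yl)acetate | COC(=O)Cc1ccco1 | intermediate
9 | methyl 2-[5-(7-methoxy-2,2-dimethylchroman-5-yl)furan-2-yl]acetate | COC(=O)Cc1ccc(-c2cc(OC)cc3c2CCC(C)(C)O3)o1 | intermediate
10 | prenol (3-methylbut-2-en-1-ol) | CC(C)=CCO | starting material
11 | 3-methylbut-2-enyl 2-[5-(7-methoxy-2,2-dimethylchroman-5-yl)furan-2-yl]acetate | CC(C)=CCOC(=O)Cc1ccc(-c2cc(OC)cc3c2CCC(C)(C)O3)o1 | intermediate
12 | prenyl trimethylsilyl ketene acetal of 11 (alkene geometry not defined and without consequence) | CC(C)=CCOC(O[Si](C)(C)C)=Cc1ccc(-c2cc(OC)cc3c2CCC(C)(C)O3)o1 | intermediate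
13 | trimethylsilyl 2-[5-(7-methoxy-2,2-dimethylchroman-5-yl)furan-2-yl]-3,3-dimethylpent-4-enoate (racemic) | C=CC(C)(C)C(C(=O)O[Si](C)(C)C)c1ccc(-c2cc(OC)cc3c2CCC(C)(C)O3)o1 | intermediate
14 | 2-[5-(7-methoxy-2,2-dimethylchroman-5-yl)furan-2-yl]-3,3-dimethylpent-4-enoic acid (racemic) | C=CC(C)(C)C(C(=O)O)c1ccc(-c2cc(OC)cc3c2CCC(C)(C)O3)o1 | intermediate
15 | 2-[5-(7-methoxy-2,2-dimethylchroman-5-yl)furan-2-yl]-3,3-dimethylpent-4-enoyl chloride (racemic) | C=CC(C)(C)C(C(=O)Cl)c1ccc(-c2cc(OC)cc3c2CCC(C)(C)O3)o1 | intermediate
16 | 2-(trimethylsilyl)ethanol | C[Si](C)(C)CCO | starting material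
17 | trichloroethylene | ClC=C(Cl)Cl | starting material
18 | (E)-[2-(1,2-dichlorovinyloxy)ethyl]trimethylsilane | Cl/C=C(/Cl)OCC[Si](C)(C)C | intermediate
19 | [2-(chloroethynyloxy)ethyl]trimethylsilane | ClC#COCC[Si](C)(C)C | intermediate
20 | lithium 2-[2-(trimethylsilyl)ethoxy]acetylide | [Li]C#COCC[Si](C)(C)C | intermediate
21 | [2-(ethynyloxy)ethyl]trimethylsilane | C#COCC[Si](C)(C)C | intermediate
22 | 2-[5-(7-methoxy-2,2-dimethylchroman-5-yl)furan-2-yl]-3,3-dimethylpenta-1,4-dien-1-one (ketene) | C=CC(C)(C)C(=C=O)c1ccc(-c2cc(OC)cc3c2CCC(C)(C)O3)o1 | intermediate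
23 | 4-[5-(7-methoxy-2,2-dimethylchroman-5-yl)furan-2-yl]-4-(2-methylbut-3-en-2-yl)-3-[2-(trimethylsilyl)ethoxy]cyclobut-2-en-1-one (racemic) | O=C1C=C(OCC[Si](C)(C)C)C1(C(C)(C)C=C)c1ccc(-c2cc(OC)cc3c2CCC(C)(C)O3)o1 | intermediate
24 | (3E)-4-[5-(7-methoxy-2,2-dimethylchroman-5-yl)furan-2-yl]-5,5-dimethyl-3-[2-(trimethylsilyl)ethoxy]hepta-1,3,6-trien-1-one (furan cis to the ketenyl group) | O=C=C/C(OCC[Si](C)(C)C)=C(\c1ccc(-c2cc(OC)cc3c2CCC(C)(C)O3)o1)C(C)(C)C=C | intermediate
25 | 7-(1,1-dimethylallyl)-2-(7-methoxy-2,2-dimethylchroman-5-yl)-6-[2-(trimethylsilyl)ethoxy]-3aH-benzofuran-4-one (racemic) | O=C1C=C(OCC[Si](C)(C)C)C(C(C)(C)C=C)=C2OC(-c3cc(OC)cc4c3CCC(C)(C)O4)=CC12 | intermediate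
26 | 7-(1,1-dimethylallyl)-2-(7-methoxy-2,2-dimethylchroman-5-yl)-6-[2-(trimethylsilyl)ethoxy]benzofuran-4-ol | C=CC(C)(C)c1c(OCC[Si](C)(C)C)cc(O)c2cc(-c3cc(OC)cc4c3CCC(C)(C)O4)oc12 | intermediate
27 | 7-(1,1-dimethylallyl)-2-(7-hydroxy-2,2-dimethylchroman-5-yl)-6-[2-(trimethylsilyl)ethoxy]benzofuran-4-ol | C=CC(C)(C)c1c(OCC[Si](C)(C)C)cc(O)c2cc(-c3cc(O)cc4c3CCC(C)(C)O4)oc12 | intermediate
28 | 7-(1,1-dimethylallyl)-2-(7-hydroxy-2,2-dimethylchroman-5-yl)benzofuran-4,6-diol | C=CC(C)(C)c1c(O)cc(O)c2cc(-c3cc(O)cc4c3CCC(C)(C)O4)oc12 | target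

## Step count and risks
Total steps: 12. Longest linear sequence: 10 steps (1, 2, 3, 5, 6, 7, 8, 10, 11, 12).

**Step 10.**
- What may go wrong:
  - Loss of HCl at the neopentyl-type alpha position may be slow.
  - Bond formation at the fully substituted ketene carbon may be slower than retro-ene decay of the ynol ether.
  - The 1,5-diene inside the cyclobutenone may undergo a Cope shift before the ring opens.
  - Inward rotation of the tert-alkyl group may lead to intramolecular ketene-alkene cycloaddition.
- Fallback, from 15 back to 28: the ring is closed without any bond formation at the crowded carbon, because C6-C7 is then the existing bond between the carbonyl and alpha carbons of 15. Acid chloride 15 C-acylates Meldrum's acid (pyridine, DMAP, CH2Cl2, 0 °C) to give 5-acyl Meldrum's acid F1. Heating with Sc(OTf)3 (10 mol %) in MeNO2 at 90 °C expels acetone and CO2. The resulting acylketene F2 acylates furan C3 intramolecularly (catalytic Friedel-Crafts acylation with Meldrum's acid derivatives). After enolisation this should give 7-(1,1-dimethylallyl)-2-(7-methoxy-2,2-dimethylchroman-5-yl)benzofuran-4,6-diol F3. NaSEt in DMF as in step 11 then cleaves the remaining methyl ether and gives 28. Steps 9 and 12 are not needed on this path.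

**Step 5.**
- What may go wrong: oxidative addition of the electron-rich, ortho-substituted bromide may be sluggish. Prolonged heating may then bring arylation at the ester alpha carbon, homocoupling, or decay of the furan.
- Fallback, from 6 and 8 back to 9: the C-H activation is replaced by a cross-coupling of two prefunctionalised partners at lower temperature. Miyaura borylation of 6 (B2pin2, PdCl2(dppf), KOAc, dioxane, 90 °C) gives 2-(7-methoxy-2,2-dimethylchroman-5-yl)-4,4,5,5-tetramethyl-1,3,2-dioxaborolane F4. NBS in DMF at 0 °C converts 8 into methyl 2-(5-bromofuran-2-yl)acetate F5. Suzuki-Miyaura coupling of the two (Pd(PPh3)4, K3PO4, dioxane/H2O, 70 °C) gives 9.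

**Step 9.**
- What may go wrong: the volatile ynol ether may be lost on isolation, and lithium-chlorine exchange may stay incomplete. The beta-silicon atom may also speed up retro-ene fragmentation on storage or during step 10.
- Fallback, from 15 back to 28: commercial ethoxyacetylene (C#COCC) replaces 21 in the procedure of step 10. Ketene 22 should then give 3-ethoxycyclobutenone F6, dienylketene F7, dienone F8 and finally 7-(1,1-dimethylallyl)-6-ethoxy-2-(7-methoxy-2,2-dimethylchroman-5-yl)benzofuran-4-ol F9. The C6 ethyl ether sits on a ring that becomes a phenoxide in base, so thiolate dealkylation is expected to stall there. Both alkyl ethers are therefore cleaved by magnesium-assisted iodide attack with neat MeMgI at 160 °C, the method used for alkene-bearing resorcinol dialkyl ethers, to give 28.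

## Further compounds
F1 | step 10 | 5-{1-hydroxy-2-[5-(7-methoxy-2,2-dimethylchroman-5-yl)furan-2-yl]-3,3-dimethylpent-4-enylidene}-2,2-dimethyl-1,3-dioxane-4,6-dione (racemic) | C=CC(C)(C)C(C(O)=C1C(=O)OC(C)(C)OC1=O)c1ccc(-c2cc(OC)cc3c2CCC(C)(C)O3)o1
F2 | step 10 | 4-[5-(7-methoxy-2,2-dimethylchroman-5-yl)furan-2-yl]-5,5-dimethylhepta-1,6-diene-1,3-dione (acylketene, racemic) | C=CC(C)(C)C(C(=O)C=C=O)c1ccc(-c2cc(OC)cc3c2CCC(C)(C)O3)o1
F3 | step 10 | 7-(1,1-dimethylallyl)-2-(7-methoxy-2,2-dimethylchroman-5-yl)benzofuran-4,6-diol | C=CC(C)(C)c1c(O)cc(O)c2cc(-c3cc(OC)cc4c3CCC(C)(C)O4)oc12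
F4 | step 5 | 2-(7-methoxy-2,2-dimethylchroman-5-yl)-4,4,5,5-tetramethyl-1,3,2-dioxaborolane | COc1cc(B2OC(C)(C)C(C)(C)O2)c2c(c1)OC(C)(C)CC2
F5 | step 5 | methyl 2-(5-bromofuran-2-yl)acetate | COC(=O)Cc1ccc(Br)o1
F6 | step 9 | 3-ethoxy-4-[5-(7-methoxy-2,2-dimethylchroman-5-yl)furan-2-yl]-4-(2-methylbut-3-en-2-yl)cyclobut-2-en-1-one (racemic) | O=C1C=C(OCC)C1(C(C)(C)C=C)c1ccc(-c2cc(OC)cc3c2CCC(C)(C)O3)o1
F7 | step 9 | (3E)-3-ethoxy-4-[5-(7-methoxy-2,2-dimethylchroman-5-yl)furan-2-yl]-5,5-dimethylhepta-1,3,6-trien-1-one | O=C=C/C(OCC)=C(\c1ccc(-c2cc(OC)cc3c2CCC(C)(C)O3)o1)C(C)(C)C=C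
F8 | step 9 | 7-(1,1-dimethylallyl)-6-ethoxy-2-(7-methoxy-2,2-dimethylchroman-5-yl)-3aH-benzofuran-4-one (racemic) | O=C1C=C(OCC)C(C(C)(C)C=C)=C2OC(-c3cc(OC)cc4c3CCC(C)(C)O4)=CC12
F9 | step 9 | 7-(1,1-dimethylallyl)-6-ethoxy-2-(7-methoxy-2,2-dimethylchroman-5-yl)benzofuran-4-ol | C=CC(C)(C)c1c(OCC)cc(O)c2cc(-c3cc(OC)cc4c3CCC(C)(C)O4)oc12
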